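**Strategy.** Everything rests on building ring B, the resorcinol-type benzo ring of the catechol-bearing dihydrobenzofuran, last and from scratch. Ring B carries C3' on C3a' between its two oxygens (C4'–OH, C7a'–O1') and C3 of the styryl-bearing unit on C6', para to C3a'. This is the 2,5-disubstituted resorcinol pattern that a thermal cyclobutenone/siloxyalkyne benzannulation delivers. Heating the 3-substituted cyclobutenone that carries the finished bromo-dihydrobenzofuran with a triisopropylsiloxyalkyne that carries C3', C2' and both aryl groups forms C3a'–C4', C7a'–C7' and C4'–C5' in one operation and joins the halves without touching four stereocentres. O1'–C2' closure, Heck styrylation and demethylation finish the synthesis.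

Key step: step 15

Remarks on the chemistry:
- Locants: unprimed atoms and ring A belong to the styryl-bearing dihydrobenzofuran (unit 1); primed atoms and ring B belong to the catechol-bearing one (unit 2).
- The cyclobutenone and the annulation product carry the (2R,3R) unit 1 and the C3' configuration of the target. The silyloxy carbinol at C2' is deliberately carried as the syn (R) epimer that the boron aldol gives most reliably. It is a spectator that is erased on ring closure, and both an ionising and an invertive closure of this epimer lead to the trans ring.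
- The α-aryl aldehyde of unit 2 is never exposed to base: it is homologated with a non-basic ylide.
- Assumption: the S-configured dirhodium carboxylate of step 5 is taken to deliver the 2R ring; should the sense of induction be the opposite, its mirror-image catalyst is used.

**Unit 1: cyclobutenone**

Step 1
Reactants: 1 4-bromo-2,6-dimethoxybenzaldehyde
Product: 2 4-bromo-2-hydroxy-6-methoxybenzaldehyde
Conditions: BCl3 (1.1 equiv), CH2Cl2, −78 to 0 °C; aq. work-up
Reagents that add atoms: none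
Why: Carbonyl-directed Lewis-acid ether cleavage should remove only one ortho methyl group, because the boron chelate between the first phenoxide and the formyl oxygen deactivates the second methoxy group.

Step 2
Reactants: 2 4-bromo-2-hydroxy-6-methoxybenzaldehyde; 3 4-methoxybenzyl chloride
Product: 4 4-bromo-2-methoxy-6-[(4-methoxybenzyl)oxy]benzaldehyde
Conditions: K2CO3, KI (cat.), DMF, 60 °C
Reagents that add atoms: none
Why: Williamson ether synthesis on the salicylaldehyde phenoxide installs the benzylic CH2 that later becomes C2 together with its 4-methoxyphenyl group.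

Step 3
Reactants: 4 4-bromo-2-methoxy-6-[(4-methoxybenzyl)oxy]benzaldehyde; 5 ethyl diazoacetate
Product: 6 ethyl 2-{4-bromo-2-methoxy-6-[(4-methoxybenzyl)oxy]phenyl}-3-hydroxyprop-2-enoate (enol form of the α-formyl arylacetate, alkene geometry not fixed)
Conditions: HBF4·OEt2 (10 mol%), CH2Cl2, −78 °C to rt
Reagents that add atoms: none
Why: Acid-catalysed addition of the diazo ester to the aldehyde followed by 1,2-aryl shift with loss of N2 (the aryl-migration mode of the Roskamp homologation, favoured by the two ortho alkoxy groups) should place the electron-rich arene on the carbon that becomes C3.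

Step 4
Reactants: 6 ethyl 2-{4-bromo-2-methoxy-6-[(4-methoxybenzyl)oxy]phenyl}-3-hydroxyprop-2-enoate
Product: 7 ethyl {4-bromo-2-methoxy-6-[(4-methoxybenzyl)oxy]phenyl}(diazo)acetate
Conditions: p-ABSA, Et3N, MeCN, 0 °C to rt
Reagents that add atoms: 4-acetamidobenzenesulfonyl azide (p-ABSA), CC(=O)Nc1ccc(cc1)S(=O)(=O)N=[N+]=[N-]
Why: Regitz deformylative diazo transfer, in which the enolate of the formyl ester attacks the sulfonyl azide and the formyl group leaves as the N-formylsulfonamide, should give the aryldiazoacetate.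

Step 5
Reactants: 7 ethyl {4-bromo-2-methoxy-6-[(4-methoxybenzyl)oxy]phenyl}(diazo)acetate
Product: 9 ethyl (2R,3R)-6-bromo-4-methoxy-2-(4-methoxyphenyl)-2,3-dihydro-1-benzofuran-3-carboxylate (trans), via cis-(2R,3S) ethyl ester 8 (not isolated)
Conditions: Rh2(S-PTTL)4 [dirhodium tetrakis(N-phthaloyl-(S)-tert-leucinate)] (1 mol%), toluene, −60 °C; then NaOEt (0.3 equiv), EtOH, rt
Reagents that add atoms: none
Why: Enantioselective intramolecular 1,5 C–H insertion of the dirhodium donor/acceptor carbene into the doubly activated benzylic C–H bond sets C2 under catalyst control and gives the cis ester, and ethoxide then epimerises only the acidic C3 centre to the thermodynamically preferred trans isomer, ring opening being a stereoelectronically disfavoured retro-5-endo-trig process.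

Step 6
Reactants: 9 ethyl (2R,3R)-6-bromo-4-methoxy-2-(4-methoxyphenyl)-2,3-dihydro-1-benzofuran-3-carboxylate
Product: 11 (2R,3R)-6-bromo-3-ethynyl-4-methoxy-2-(4-methoxyphenyl)-2,3-dihydro-1-benzofuran, via aldehyde 10 (not isolated)
Conditions: DIBAL-H (1.2 equiv), CH2Cl2, −78 °C; then MeOH, dimethyl (1-diazo-2-oxopropyl)phosphonate, K2CO3, −78 °C to rt
Reagents that add atoms: dimethyl (1-diazo-2-oxopropyl)phosphonate (Ohira–Bestmann reagent), COP(=O)(OC)C(=[N+]=[N-])C(C)=O
Why: One-pot partial reduction and Seyferth–Gilbert homologation (Ohira–Bestmann modification) should turn the ester into the terminal alkyne, and the intermediate aldehyde can only equilibrate at C3 towards the trans isomer that is already present, so no stereochemical information is lost.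

Step 7
Reactants: 11 (2R,3R)-6-bromo-3-ethynyl-4-methoxy-2-(4-methoxyphenyl)-2,3-dihydro-1-benzofuran
Product: 13 3-[(2R,3R)-6-bromo-4-methoxy-2-(4-methoxyphenyl)-2,3-dihydro-1-benzofuran-3-yl]cyclobut-2-en-1-one, via cyclobuteniminium triflate 12 (not isolated)
Conditions: N,N-dimethylacetamide, Tf2O, 2,4,6-collidine, ClCH2CH2Cl, −15 °C to reflux; then H2O, rt
Reagents that add atoms: N,N-dimethylacetamide, CC(=O)N(C)C; water, O
Why: Keteniminium–alkyne [2+2] cycloaddition, in which the electrophilic central carbon of the keteniminium ion bonds to the terminal alkyne carbon, followed by hydrolysis of the cyclobuteniminium salt should give the 3-substituted cyclobutenone without ever exposing the C3–H to base.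

**Unit 2: siloxyalkyne**

Step 8
Reactants: 14 (3,5-dimethoxyphenyl)acetic acid; 15 (R)-4-benzyl-1,3-oxazolidin-2-one
Product: 17 (R)-4-benzyl-3-[(3,5-dimethoxyphenyl)acetyl]-1,3-oxazolidin-2-one, via mixed pivalic anhydride 16 (not isolated)
Conditions: PivCl, Et3N, THF, −20 °C; then LiCl, 15, rt
Reagents that add atoms: none
Why: N-Acylation of the Evans auxiliary through the mixed pivalic anhydride, which the lithium-activated oxazolidinone attacks at the less hindered arylacetyl carbonyl, should give the imide.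

Step 9
Reactants: 17 (R)-4-benzyl-3-[(3,5-dimethoxyphenyl)acetyl]-1,3-oxazolidin-2-one; 18 3,4-dimethoxybenzaldehyde
Product: 20 (R)-4-benzyl-3-[(2R,3R)-3-(3,4-dimethoxyphenyl)-2-(3,5-dimethoxyphenyl)-3-hydroxypropanoyl]-1,3-oxazolidin-2-one (syn aldol), via dibutylboron Z-enolate 19 (not isolated)
Conditions: Bu2BOTf, i-Pr2NEt, CH2Cl2, −78 to 0 °C; then 18, −78 to 0 °C; pH 7 buffer, MeOH, H2O2
Reagents that add atoms: none
Why: Evans syn-aldol reaction, in which the Z boron enolate reacts through a Zimmerman–Traxler chair on the face away from the benzyl group of the auxiliary, sets the α-carbon (the future C3') and gives the syn carbinol at the future C2'.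

Step 10
Reactants: 20 (R)-4-benzyl-3-[(2R,3R)-3-(3,4-dimethoxyphenyl)-2-(3,5-dimethoxyphenyl)-3-hydroxypropanoyl]-1,3-oxazolidin-2-one
Product: 21 (2R,3R)-3-(3,4-dimethoxyphenyl)-2-(3,5-dimethoxyphenyl)-3-hydroxy-N-methoxy-N-methylpropanamide
Conditions: MeNHOMe·HCl, AlMe3, CH2Cl2, −10 to 0 °C
Reagents that add atoms: N,O-dimethylhydroxylamine hydrochloride, CNOC.Cl
Why: Weinreb transamidation of the aldol imide, assisted by the aluminium alkoxide of the free β-hydroxyl group, should release the auxiliary without enolising the α-aryl centre.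

Step 11
Reactants: 21 (2R,3R)-3-(3,4-dimethoxyphenyl)-2-(3,5-dimethoxyphenyl)-3-hydroxy-N-methoxy-N-methylpropanamide
Product: 22 (2R,3R)-3-{[tert-butyl(dimethyl)silyl]oxy}-3-(3,4-dimethoxyphenyl)-2-(3,5-dimethoxyphenyl)-N-methoxy-N-methylpropanamide
Conditions: TBSOTf, 2,6-lutidine, CH2Cl2, 0 °C
Reagents that add atoms: tert-butyldimethylsilyl triflate, CC(C)(C)[Si](C)(C)OS(=O)(=O)C(F)(F)F
Why: Silylation of the hindered benzylic alcohol with the silyl triflate and a non-nucleophilic base protects the C2' oxygen for the organolithium steps and for the ketene chemistry.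

Step 12
Reactants: 22 (2R,3R)-3-{[tert-butyl(dimethyl)silyl]oxy}-3-(3,4-dimethoxyphenyl)-2-(3,5-dimethoxyphenyl)-N-methoxy-N-methylpropanamide
Product: 23 (2R,3R)-3-{[tert-butyl(dimethyl)silyl]oxy}-3-(3,4-dimethoxyphenyl)-2-(3,5-dimethoxyphenyl)propanal
Conditions: DIBAL-H, THF, −78 °C; Rochelle salt work-up; used crude at once
Reagents that add atoms: none
Why: Hydride reduction of the Weinreb amide stops at the chelated tetrahedral intermediate and should give the aldehyde on work-up, and the configurationally labile α-aryl aldehyde is carried on without chromatography.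

Step 13
Reactants: 23 (2R,3R)-3-{[tert-butyl(dimethyl)silyl]oxy}-3-(3,4-dimethoxyphenyl)-2-(3,5-dimethoxyphenyl)propanal
Product: 24 tert-butyl{[(1R,2R)-4,4-dibromo-1-(3,4-dimethoxyphenyl)-2-(3,5-dimethoxyphenyl)but-3-en-1-yl]oxy}dimethylsilane
Conditions: CBr4, PPh3, 2,6-lutidine, CH2Cl2, 0 °C
Reagents that add atoms: carbon tetrabromide, BrC(Br)(Br)Br
Why: Ramirez dibromo-olefination (first stage of the Corey–Fuchs sequence) with a non-basic ylide should homologate the aldehyde without epimerising the C3' centre, which then ceases to be α to a carbonyl group.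

Step 14
Reactants: 24 tert-butyl{[(1R,2R)-4,4-dibromo-1-(3,4-dimethoxyphenyl)-2-(3,5-dimethoxyphenyl)but-3-en-1-yl]oxy}dimethylsilane
Product: 27 {[(3S,4R)-4-{[tert-butyl(dimethyl)silyl]oxy}-4-(3,4-dimethoxyphenyl)-3-(3,5-dimethoxyphenyl)but-1-yn-1-yl]oxy}tri(propan-2-yl)silane, via lithium acetylide 25 (not isolated), via lithium ynolate 26 (not isolated)
Conditions: n-BuLi (2.05 equiv), THF, −78 °C; then t-BuOOLi (from t-BuOOH, LiHMDS), −78 to 0 °C; then TIPSOTf, −78 to 0 °C
Reagents that add atoms: lithium tert-butyl peroxide, CC(C)(C)OO[Li]; triisopropylsilyl triflate, CC(C)[Si](C(C)C)(C(C)C)OS(=O)(=O)C(F)(F)F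
Why: Bromine–lithium exchange and Fritsch–Buttenberg–Wiechell rearrangement (second stage of the Corey–Fuchs sequence) should give the lithium acetylide, which the lithium peroxide oxidises to the ynolate and the bulky silyl triflate traps on oxygen, the acetylide and ynolate charges protecting the propargylic C3'–H from deprotonation.

**Union and endgame**

Step 15
Reactants: 13 3-[(2R,3R)-6-bromo-4-methoxy-2-(4-methoxyphenyl)-2,3-dihydro-1-benzofuran-3-yl]cyclobut-2-en-1-one; 27 {[(3S,4R)-4-{[tert-butyl(dimethyl)silyl]oxy}-4-(3,4-dimethoxyphenyl)-3-(3,5-dimethoxyphenyl)but-1-yn-1-yl]oxy}tri(propan-2-yl)silane (1.3 equiv)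
Product: 32 5-[(2R,3R)-6-bromo-4-methoxy-2-(4-methoxyphenyl)-2,3-dihydro-1-benzofuran-3-yl]-2-[(1S,2R)-2-{[tert-butyl(dimethyl)silyl]oxy}-2-(3,4-dimethoxyphenyl)-1-(3,5-dimethoxyphenyl)ethyl]-3-{[tri(propan-2-yl)silyl]oxy}phenol, via vinylketene 28 (not isolated), via vinylcyclobutenone 29 (not isolated), via dienylketene 30 (not isolated), via cyclohexadienone 31 (not isolated)
Conditions: toluene (degassed), 80 °C, then 110 °C
Reagents that add atoms: none
Why: Danheiser benzannulation: thermal 4π electrocyclic opening of 13 gives vinylketene 28, whose ketene C=C undergoes a regiospecific [2+2] cycloaddition with the electron-rich siloxyalkyne, the nucleophilic alkyne carbon β to oxygen bonding to the ketene carbonyl carbon (C3a'–C4') and the oxygen-bearing carbon to the former cyclobutenone C2 (C7a'–C7'). The resulting 4-vinylcyclobutenone 29 opens again (4π) to dienylketene 30, ring B closes by a thermal disrotatory 6π electrocyclisation that forms C4'–C5', and cyclohexadienone 31 tautomerises to the phenol. The closest known reaction type is the benzannulation of 3-alkylcyclobutenones with 1-siloxyalkynes to resorcinol monosilyl ethers, applied here to α-branched partners. No stereocentre is created, and the four existing ones should survive because the cascade is neutral and base-free, so neither the C3–H next to the ketene system nor the benzylic C3'–H is removed. The only selectivity needed is the regiochemistry of the [2+2] step, which the polarisation of the ynol ether secures: it places C3' between the two oxygens and C3 para to it, and the slight excess of 27 limits acylation of the product phenol by the vinylketene.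

Step 16
Reactants: 32 (the ring B resorcinol monosilyl ether of step 15)
Product: 34 (2S,3S)-6-[(2R,3R)-6-bromo-4-methoxy-2-(4-methoxyphenyl)-2,3-dihydro-1-benzofuran-3-yl]-2-(3,4-dimethoxyphenyl)-3-(3,5-dimethoxyphenyl)-2,3-dihydro-1-benzofuran-4-ol, via resorcinol carbinol 33 (not isolated)
Conditions: TBAF, THF, 0 °C to rt; then TsOH·H2O (excess over fluoride), 40 °C
Reagents that add atoms: none
Why: Fluoride desilylation frees both ring B phenols and the benzylic alcohol, and acid-mediated cyclodehydration through the 3,4-dimethoxybenzyl cation (5-exo capture by either of the two equivalent phenols) should form O1'–C2' trans to the C3' aryl group, the preferred outcome that an invertive closure of this syn carbinol would give as well.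

Step 17
Reactants: 34 (the bromide of step 16); 35 4-methoxystyrene
Product: 36 (2S,3S)-2-(3,4-dimethoxyphenyl)-3-(3,5-dimethoxyphenyl)-6-{(2R,3R)-4-methoxy-2-(4-methoxyphenyl)-6-[(E)-2-(4-methoxyphenyl)ethenyl]-2,3-dihydro-1-benzofuran-3-yl}-2,3-dihydro-1-benzofuran-4-ol
Conditions: Pd(OAc)2 (5 mol%), P(o-tol)3, Et3N, DMF, 100 °C
Reagents that add atoms: none
Why: Mizoroki–Heck coupling of the aryl bromide with the styrene should give the E-stilbene by syn insertion and syn β-hydride elimination, the free phenol and both dihydrobenzofurans being inert to the neutral palladium cycle.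

Step 18
Reactants: 36 (the heptamethyl ether of step 17)
Product: 37 CNP0107857.3, 4-[(2S,3S)-3-(3,5-dihydroxyphenyl)-4-hydroxy-6-{(2R,3R)-4-hydroxy-2-(4-hydroxyphenyl)-6-[(E)-2-(4-hydroxyphenyl)ethenyl]-2,3-dihydro-1-benzofuran-3-yl}-2,3-dihydro-1-benzofuran-2-yl]benzene-1,2-diol
Conditions: BBr3 (excess), CH2Cl2, −78 to 0 °C; then MeOH, H2O
Reagents that add atoms: none
Why: Lewis-acid cleavage of all seven aryl methyl ethers by bromide attack on the boron-complexed methyl groups should give the octaphenol, and any reversible ionisation at C2 or C2' can only reclose trans because C3 and C3' are not touched.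

**Compound list**

1 | 4-bromo-2,6-dimethoxybenzaldehyde | COc1cc(Br)cc(OC)c1C=O | starting material
2 | 4-bromo-2-hydroxy-6-methoxybenzaldehyde | COc1cc(Br)cc(O)c1C=O | intermediate
3 | 4-methoxybenzyl chloride | COc1ccc(CCl)cc1 | starting material
4 | 4-bromo-2-methoxy-6-[(4-methoxybenzyl)oxy]benzaldehyde | COc1ccc(COc2cc(Br)cc(OC)c2C=O)cc1 | intermediate
5 | ethyl diazoacetate | CCOC(=O)C=[N+]=[N-] | starting material
6 | ethyl 2-{4-bromo-2-methoxy-6-[(4-methoxybenzyl)oxy]phenyl}-3-hydroxyprop-2-enoate | CCOC(=O)C(=CO)c1c(OC)cc(Br)cc1OCc1ccc(OC)cc1 | intermediate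
7 | ethyl {4-bromo-2-methoxy-6-[(4-methoxybenzyl)oxy]phenyl}(diazo)acetate | CCOC(=O)C(=[N+]=[N-])c1c(OC)cc(Br)cc1OCc1ccc(OC)cc1 | intermediate
8 | ethyl (2R,3S)-6-bromo-4-methoxy-2-(4-methoxyphenyl)-2,3-dihydro-1-benzofuran-3-carboxylate (cis) | Brc1cc(OC)c2c(c1)O[C@@H](c1ccc(OC)cc1)[C@H]2C(=O)OCC | intermediate
9 | ethyl (2R,3R)-6-bromo-4-methoxy-2-(4-methoxyphenyl)-2,3-dihydro-1-benzofuran-3-carboxylate (trans) | Brc1cc(OC)c2c(c1)O[C@@H](c1ccc(OC)cc1)[C@@H]2C(=O)OCC | intermediate
10 | (2R,3R)-6-bromo-4-methoxy-2-(4-methoxyphenyl)-2,3-dihydro-1-benzofuran-3-carbaldehyde | Brc1cc(OC)c2c(c1)O[C@@H](c1ccc(OC)cc1)[C@@H]2C=O | intermediate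
11 | (2R,3R)-6-bromo-3-ethynyl-4-methoxy-2-(4-methoxyphenyl)-2,3-dihydro-1-benzofuran | Brc1cc(OC)c2c(c1)O[C@@H](c1ccc(OC)cc1)[C@@H]2C#C | intermediate
12 | N-{3-[(2R,3R)-6-bromo-4-methoxy-2-(4-methoxyphenyl)-2,3-dihydro-1-benzofuran-3-yl]cyclobut-2-en-1-ylidene}-N-methylmethanaminium triflate | Brc1cc(OC)c2c(c1)O[C@@H](c1ccc(OC)cc1)[C@@H]2C1=CC(=[N+](C)C)C1.[O-]S(=O)(=O)C(F)(F)F | intermediate
13 | 3-[(2R,3R)-6-bromo-4-methoxy-2-(4-methoxyphenyl)-2,3-dihydro-1-benzofuran-3-yl]cyclobut-2-en-1-one | Brc1cc(OC)c2c(c1)O[C@@H](c1ccc(OC)cc1)[C@@H]2C1=CC(=O)C1 | intermediate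
14 | (3,5-dimethoxyphenyl)acetic acid | COc1cc(CC(=O)O)cc(OC)c1 | starting material
15 | (R)-4-benzyl-1,3-oxazolidin-2-one | O=C1N[C@H](Cc2ccccc2)CO1 | starting material
16 | (3,5-dimethoxyphenyl)acetic pivalic anhydride | COc1cc(CC(=O)OC(=O)C(C)(C)C)cc(OC)c1 | intermediate
17 | (R)-4-benzyl-3-[(3,5-dimethoxyphenyl)acetyl]-1,3-oxazolidin-2-one | O=C1OC[C@@H](Cc2ccccc2)N1C(=O)Cc1cc(OC)cc(OC)c1 | intermediate
18 | 3,4-dimethoxybenzaldehyde | COc1ccc(C=O)cc1OC | starting material
19 | dibutylboron Z-enolate of 17 | CCCCB(CCCC)O/C(=C\c1cc(OC)cc(OC)c1)N1C(=O)OC[C@H]1Cc1ccccc1 | intermediate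
20 | (R)-4-benzyl-3-[(2R,3R)-3-(3,4-dimethoxyphenyl)-2-(3,5-dimethoxyphenyl)-3-hydroxypropanoyl]-1,3-oxazolidin-2-one | O=C1OC[C@@H](Cc2ccccc2)N1C(=O)[C@H](c1cc(OC)cc(OC)c1)[C@@H](O)c1ccc(OC)c(OC)c1 | intermediate
21 | (2R,3R)-3-(3,4-dimethoxyphenyl)-2-(3,5-dimethoxyphenyl)-3-hydroxy-N-methoxy-N-methylpropanamide | CON(C)C(=O)[C@H](c1cc(OC)cc(OC)c1)[C@@H](O)c1ccc(OC)c(OC)c1 | intermediate
22 | (2R,3R)-3-{[tert-butyl(dimethyl)silyl]oxy}-3-(3,4-dimethoxyphenyl)-2-(3,5-dimethoxyphenyl)-N-methoxy-N-methylpropanamide | CON(C)C(=O)[C@H](c1cc(OC)cc(OC)c1)[C@@H](O[Si](C)(C)C(C)(C)C)c1ccc(OC)c(OC)c1 | intermediate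
23 | (2R,3R)-3-{[tert-butyl(dimethyl)silyl]oxy}-3-(3,4-dimethoxyphenyl)-2-(3,5-dimethoxyphenyl)propanal | O=C[C@H](c1cc(OC)cc(OC)c1)[C@@H](O[Si](C)(C)C(C)(C)C)c1ccc(OC)c(OC)c1 | intermediate
24 | tert-butyl{[(1R,2R)-4,4-dibromo-1-(3,4-dimethoxyphenyl)-2-(3,5-dimethoxyphenyl)but-3-en-1-yl]oxy}dimethylsilane | BrC(Br)=C[C@H](c1cc(OC)cc(OC)c1)[C@@H](O[Si](C)(C)C(C)(C)C)c1ccc(OC)c(OC)c1 | intermediate
25 | lithium acetylide formed from 24 (stereocentres as in 27) | [Li]C#C[C@H](c1cc(OC)cc(OC)c1)[C@@H](O[Si](C)(C)C(C)(C)C)c1ccc(OC)c(OC)c1 | intermediate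
26 | lithium ynolate formed from 25 (stereocentres as in 27) | [Li]OC#C[C@H](c1cc(OC)cc(OC)c1)[C@@H](O[Si](C)(C)C(C)(C)C)c1ccc(OC)c(OC)c1 | intermediate
27 | {[(3S,4R)-4-{[tert-butyl(dimethyl)silyl]oxy}-4-(3,4-dimethoxyphenyl)-3-(3,5-dimethoxyphenyl)but-1-yn-1-yl]oxy}tri(propan-2-yl)silane | CC(C)[Si](C(C)C)(C(C)C)OC#C[C@H](c1cc(OC)cc(OC)c1)[C@@H](O[Si](C)(C)C(C)(C)C)c1ccc(OC)c(OC)c1 | intermediate
28 | 3-[(2R,3R)-6-bromo-4-methoxy-2-(4-methoxyphenyl)-2,3-dihydro-1-benzofuran-3-yl]buta-1,3-dien-1-one (vinylketene) | Brc1cc(OC)c2c(c1)O[C@@H](c1ccc(OC)cc1)[C@@H]2C(=C)C=C=O | intermediate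
29 | 4-{1-[(2R,3R)-unit 1-3-yl]ethenyl}-2-[(1S,2R)-2-silyloxy-1,2-diarylethyl]-3-{[tri(propan-2-yl)silyl]oxy}cyclobut-2-en-1-one (C4 of the four-membered ring not defined) | Brc1cc(OC)c2c(c1)O[C@@H](c1ccc(OC)cc1)[C@@H]2C(=C)C1C(=O)C([C@H](c3cc(OC)cc(OC)c3)[C@@H](O[Si](C)(C)C(C)(C)C)c3ccc(OC)c(OC)c3)=C1O[Si](C(C)C)(C(C)C)C(C)C | intermediate
30 | (3E)-2-[(1S,2R)-2-silyloxy-1,2-diarylethyl]-5-[(2R,3R)-unit 1-3-yl]-3-{[tri(propan-2-yl)silyl]oxy}hexa-1,3,5-trien-1-one (dienylketene, ketenyl and vinyl groups cis) | Brc1cc(OC)c2c(c1)O[C@@H](c1ccc(OC)cc1)[C@@H]2C(=C)/C=C(O[Si](C(C)C)(C(C)C)C(C)C)\C(=C=O)[C@H](c1cc(OC)cc(OC)c1)[C@@H](O[Si](C)(C)C(C)(C)C)c1ccc(OC)c(OC)c1 | intermediate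
31 | 2-[(1S,2R)-2-silyloxy-1,2-diarylethyl]-5-[(2R,3R)-unit 1-3-yl]-3-{[tri(propan-2-yl)silyl]oxy}cyclohexa-2,4-dien-1-one | Brc1cc(OC)c2c(c1)O[C@@H](c1ccc(OC)cc1)[C@@H]2C1=CC(O[Si](C(C)C)(C(C)C)C(C)C)=C([C@H](c3cc(OC)cc(OC)c3)[C@@H](O[Si](C)(C)C(C)(C)C)c3ccc(OC)c(OC)c3)C(=O)C1 | intermediate
32 | 5-[(2R,3R)-6-bromo-4-methoxy-2-(4-methoxyphenyl)-2,3-dihydro-1-benzofuran-3-yl]-2-[(1S,2R)-2-{[tert-butyl(dimethyl)silyl]oxy}-2-(3,4-dimethoxyphenyl)-1-(3,5-dimethoxyphenyl)ethyl]-3-{[tri(propan-2-yl)silyl]oxy}phenol | Brc1cc(OC)c2c(c1)O[C@@H](c1ccc(OC)cc1)[C@@H]2c1cc(O)c(c(O[Si](C(C)C)(C(C)C)C(C)C)c1)[C@H](c1cc(OC)cc(OC)c1)[C@@H](O[Si](C)(C)C(C)(C)C)c1ccc(OC)c(OC)c1 | intermediate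
33 | 5-[(2R,3R)-6-bromo-4-methoxy-2-(4-methoxyphenyl)-2,3-dihydro-1-benzofuran-3-yl]-2-[(1S,2R)-2-(3,4-dimethoxyphenyl)-1-(3,5-dimethoxyphenyl)-2-hydroxyethyl]benzene-1,3-diol | Brc1cc(OC)c2c(c1)O[C@@H](c1ccc(OC)cc1)[C@@H]2c1cc(O)c(c(O)c1)[C@H](c1cc(OC)cc(OC)c1)[C@@H](O)c1ccc(OC)c(OC)c1 | intermediate
34 | (2S,3S)-6-[(2R,3R)-6-bromo-4-methoxy-2-(4-methoxyphenyl)-2,3-dihydro-1-benzofuran-3-yl]-2-(3,4-dimethoxyphenyl)-3-(3,5-dimethoxyphenyl)-2,3-dihydro-1-benzofuran-4-ol | Brc1cc(OC)c2c(c1)O[C@@H](c1ccc(OC)cc1)[C@@H]2c1cc(O)c2c(c1)O[C@H](c1ccc(OC)c(OC)c1)[C@H]2c1cc(OC)cc(OC)c1 | intermediate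
35 | 4-methoxystyrene | COc1ccc(C=C)cc1 | starting material
36 | (2S,3S)-2-(3,4-dimethoxyphenyl)-3-(3,5-dimethoxyphenyl)-6-{(2R,3R)-4-methoxy-2-(4-methoxyphenyl)-6-[(E)-2-(4-methoxyphenyl)ethenyl]-2,3-dihydro-1-benzofuran-3-yl}-2,3-dihydro-1-benzofuran-4-ol | COc1ccc(/C=C/c2cc(OC)c3c(c2)O[C@@H](c2ccc(OC)cc2)[C@@H]3c2cc(O)c3c(c2)O[C@H](c2ccc(OC)c(OC)c2)[C@H]3c2cc(OC)cc(OC)c2)cc1 | intermediate
37 | CNP0107857.3, 4-[(2S,3S)-3-(3,5-dihydroxyphenyl)-4-hydroxy-6-{(2R,3R)-4-hydroxy-2-(4-hydroxyphenyl)-6-[(E)-2-(4-hydroxyphenyl)ethenyl]-2,3-dihydro-1-benzofuran-3-yl}-2,3-dihydro-1-benzofuran-2-yl]benzene-1,2-diol | Oc1ccc(/C=C/c2cc(O)c3c(c2)O[C@@H](c2ccc(O)cc2)[C@@H]3c2cc(O)c3c(c2)O[C@H](c2ccc(O)c(O)c2)[C@H]3c2cc(O)cc(O)c2)cc1 | target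

**Step count and risks**

Total step count: 18 (steps 1–7 for the cyclobutenone, steps 8–14 for the siloxyalkyne, steps 15–18 for union and endgame). Longest linear sequence: 11 steps (steps 1–7 and 15–18; the branch through steps 8–14 is equally long).

Steps most likely to fail:

Step 15. The bimolecular [2+2] capture of the vinylketene by the α-branched siloxyalkyne may be too slow, so that ketene self-condensation and O-acylation of the product phenol take over. The fallback assembles the 4-vinylcyclobutenone stepwise, so that the hindered alkyne meets a small and much more electrophilic ketene, and the halves are joined by a cross-coupling. It sets out from 27 and 11. Dichloroketene (Cl3CCOCl, zinc–copper couple, Et2O/DME) should add to 27 with the same polarity control to give the 4,4-dichloro-3-siloxycyclobutenone F1. Zinc dust in AcOH/TMEDA/EtOH at low temperature with one equivalent of reductant should remove one chlorine and give the 4-chlorocyclobutenone F2. In parallel, Markovnikov hydrostannation of 11 (Bu3SnH, Mo(CO)3(CNt-Bu)3 as catalyst, THF) should give the 1,1-disubstituted vinylstannane F3. Stille coupling of F2 with F3 (PdCl2(PhCN)2, tri(2-furyl)phosphine, dioxane) gives 29, where the fallback rejoins the route; on warming, 29 continues through 30 and 31 to 32.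

Step 7. The activated amide may attack the electron-rich arene rings instead of the alkyne, or the cyclobutenone double bond may migrate during iminium hydrolysis. The fallback uses a ketene that is not an arene electrophile and a reductive rather than hydrolytic release of the enone. From 11, dichloroketene (Cl3CCOCl, zinc–copper couple, DME/Et2O) should give the 4,4-dichlorocyclobutenone F4, and reductive dechlorination (zinc dust, AcOH, TMEDA, EtOH, 0 °C) returns to the route at 13.

Step 18. Sevenfold ether cleavage in the presence of the electron-rich stilbene may suffer from protonation of the alkene, cationic oligomerisation or incomplete demethylation. The fallback removes the methyl groups before the alkene exists and brings the last phenol in as an ester. From 34, BBr3 in CH2Cl2 should give the bromo heptaphenol F5, and Ac2O/pyridine its heptaacetate F6. Heck coupling of F6 with 4-acetoxystyrene (Pd(OAc)2, P(o-tol)3, Et3N, DMF) should give the octaacetate F7 of the target. Degassed K2CO3/MeOH at 0 °C then returns to the route at 37.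

Further compounds
F1 | step 15 | 4,4-dichloro-2-[(1S,2R)-2-{[tert-butyl(dimethyl)silyl]oxy}-2-(3,4-dimethoxyphenyl)-1-(3,5-dimethoxyphenyl)ethyl]-3-{[tri(propan-2-yl)silyl]oxy}cyclobut-2-en-1-one | O=C1C([C@H](c2cc(OC)cc(OC)c2)[C@@H](O[Si](C)(C)C(C)(C)C)c2ccc(OC)c(OC)c2)=C(O[Si](C(C)C)(C(C)C)C(C)C)C1(Cl)Cl
F2 | step 15 | 4-chloro-2-[(1S,2R)-2-{[tert-butyl(dimethyl)silyl]oxy}-2-(3,4-dimethoxyphenyl)-1-(3,5-dimethoxyphenyl)ethyl]-3-{[tri(propan-2-yl)silyl]oxy}cyclobut-2-en-1-one (C4 not defined) | O=C1C([C@H](c2cc(OC)cc(OC)c2)[C@@H](O[Si](C)(C)C(C)(C)C)c2ccc(OC)c(OC)c2)=C(O[Si](C(C)C)(C(C)C)C(C)C)C1Cl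
F3 | step 15 | tributyl{1-[(2R,3R)-6-bromo-4-methoxy-2-(4-methoxyphenyl)-2,3-dihydro-1-benzofuran-3-yl]ethenyl}stannane | Brc1cc(OC)c2c(c1)O[C@@H](c1ccc(OC)cc1)[C@@H]2C(=C)[Sn](CCCC)(CCCC)CCCC
F4 | step 7 | 3-[(2R,3S)-6-bromo-4-methoxy-2-(4-methoxyphenyl)-2,3-dihydro-1-benzofuran-3-yl]-4,4-dichlorocyclobut-2-en-1-one | Brc1cc(OC)c2c(c1)O[C@@H](c1ccc(OC)cc1)[C@@H]2C1=CC(=O)C1(Cl)Cl
F5 | step 18 | bromo heptaphenol, the fully demethylated form of 34 with unchanged configuration | Brc1cc(O)c2c(c1)O[C@@H](c1ccc(O)cc1)[C@@H]2c1cc(O)c2c(c1)O[C@H](c1ccc(O)c(O)c1)[C@H]2c1cc(O)cc(O)c1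
F6 | step 18 | heptaacetate of F5 | Brc1cc(OC(C)=O)c2c(c1)O[C@@H](c1ccc(OC(C)=O)cc1)[C@@H]2c1cc(OC(C)=O)c2c(c1)O[C@H](c1ccc(OC(C)=O)c(OC(C)=O)c1)[C@H]2c1cc(OC(C)=O)cc(OC(C)=O)c1
F7 | step 18 | octaacetate of the target | CC(=O)Oc1ccc(/C=C/c2cc(OC(C)=O)c3c(c2)O[C@@H](c2ccc(OC(C)=O)cc2)[C@@H]3c2cc(OC(C)=O)c3c(c2)O[C@H](c2ccc(OC(C)=O)c(OC(C)=O)c2)[C@H]3c2cc(OC(C)=O)cc(OC(C)=O)c2)cc1
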